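## Structural features

Praesorether F (25) is an achiral triaryl system. Ring A is a methyl orsellinate unit (C1 ester, C2 and C4 hydroxyls, C6 methyl) substituted at C3. Ring B is an orcinol-derived ring (C1' to C6') with hydroxyls at C2' and C6', methyl at C4' and a third oxygen at C5'. Ring C (C1'' to C6'') is a methyl haematommate unit. Ring A is joined to ring B by a methylene between C3 and C1', a carbon flanked by two hydroxyls on each ring; ring B is joined to ring C by the diaryl ether C5'–O–C1''. There is no stereocentre, so the whole difficulty is constitutional.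

Ring C carries six different substituents in a fixed order: aryloxy (C1''), CHO (C2''), OH (C3''), H (C4''), CH3 (C5''), CO2CH3 (C6''). The ether carbon C1'' lies between the formyl- and ester-bearing carbons and C5' lies between C4'–CH3 and C6'–OH, so all four positions ortho to the ether oxygen are occupied; this ether is the real difficulty. Ring B is 1,2,4-trioxygenated, and any precursor with C1' and C3' both free offers two similarly activated positions to an electrophile. Fragile groups are the salicylaldehyde, the two methyl esters, the electron-rich ring B and the 2,6-dihydroxybenzyl linkage, which ionises to an ortho-quinone methide.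

The key step exploits the meta relation of the oxygens on C1'' and C3'' with a carbon substituent on C2'' between them and the ester para to the hydroxyl. This is exactly the pattern written by a benzannulation of a vinylketene with an alkynyl ether, so ring C can be grown around the ether oxygen and the hindered aryl–oxygen bond never has to be made at an arene.

## Logic of the disconnections

25 ⇒ 23 + 24. The bond cut is the one between the benzylic carbon on C1' and C3 of ring A. Ring A then is commercial 24, whose C3 between the two hydroxyls is its expected site for benzylic cations. The one-carbon unit stays on ring B, where its place at C1' can be fixed at the very start. The forward step must ionise 23 at the benzylic carbon under mild acid and keep 23 dilute so that 24 is alkylated rather than C3' of a second molecule of 23.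

23 ⇒ 22 ⇒ 21 ⇒ 20. These are adjustments only: two O–CH2OCH3 bonds are cut (MOM ethers), and the formyl group on C2'' is traced back through CH2OH to CH2OSi. C2'' is carried at the alcohol level because the alkyne of the key step must stay nucleophilic. The benzylic methyl ether on C1' has to survive the MOM removal, and in acidic methanol it can only exchange with the solvent.

20 ⇒ 13 + 16 (key disconnection). Three ring C bonds are cut: C1''–C6'', C2''–C3'' and C3''–C4''. Ring C disappears completely. C1'' and C2'' come from the alkyne of 13; C3'', C4'', C5'' and C6'' come from 17, which is made in the flask from 16. The hindered ether becomes an oxygen–carbon bond at an sp carbon already present in 13, and all six substituents are placed by connectivity. In one sentence: ring C of 20 is grown around the ether oxygen of 13 by benzannulation with 17. The forward step needs the [2+2] event to occur with the correct orientation and through the C=C bond of 17, followed by the 4π opening and 6π closure.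

13 ⇒ 9 ⇒ 8. The bonds cut are O–C1'' (as an O–C(sp) bond) and C2''–CH2O. The two alkyne carbons come from trichloroethylene and the future formyl carbon from formaldehyde. The phenoxide of 8 adds to an sp carbon, so its two ortho substituents do not matter. The step must tolerate n-BuLi, which is why ring A with its ester is attached only at the end.

8 ⇒ 5 ⇒ 4. The C5'–O bond is traced back to C–Br and then to C–H. Because 4 is symmetric, its two free ring positions are equivalent and bromination has a single outcome.

4 ⇒ 2 ⇒ 1. The C1'–CH2 bond is cut. Lithiation of 2 between its two MOM ethers fixes the position of the bridge carbon with certainty, and 1 is commercial.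

16 ⇒ 15 ⇒ 14. Functional group changes only; 14 is commercial and already holds C3'', C4'', C5'' with its methyl and C6'' with its ester.

## Other disconnections considered

Alternative 1: Cut the C5'–O–C1'' bond between two finished benzene rings (the first idea). The forward key step is SNAr of the potassium salt of 2,4-dimethoxy-6-methylphenol A1 on methyl 2-fluoro-3-formyl-4-methoxy-6-methylbenzoate A2 to give diaryl ether A3, followed by demethylation and Friedel–Crafts bridging with a ring A benzylic electrophile.
- The bond would form at a carbon flanked by formyl- and ester-bearing carbons with a nucleophile flanked by methyl and methoxy, so the addition intermediate carries four ortho substituents.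
- The formyl group of A2 is itself an electrophile for the phenoxide.
- A2 needs about four steps of its own, so nothing is saved.
- After the coupling ring B has two free activated positions, and an orcinol-type ring is expected to react at the one para to a hydroxyl (C3'), the wrong one.
- Three aryl methyl ethers would have to be cleaved beside two methyl esters.

The chosen plan fixes C1' before ring C exists and makes the ether bond at an unhindered sp carbon.

Alternative 2: Cut C1''–C2'' and C5''–C6'' and make ring C from another ring. The forward key step is a Diels–Alder reaction of 3-formyl-4-hydroxy-6-methyl-2H-pyran-2-one A5 with alkynoate A4 (from 11 by C-carbomethoxylation) to the bridged lactone A6, which loses CO2 to give 22 directly.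
- This would save two steps, but both partners are push–pull systems: C3 of A5 is deactivated by the formyl group and the alkyne of A4 by the ester, so neither electron demand is well served.
- High temperatures would be needed, at which the acidic hydroxyl of A5 can add to the ketene-acetal-like carbon of A4.
- The regiochemistry rests on a weak polarisation.

The ketene route reaches the same arene through a [2+2] event between a strongly electrophilic and a strongly nucleophilic partner at room temperature.

Alternative 3: Cut C1''–O at a non-aromatic stage of ring C and aromatise late. Vilsmeier–Haack chloroformylation of 5-methylcyclohexane-1,3-dione A7 gives chloro-enal A8; addition–elimination by the phenoxide of 8 gives vinylogous ester A9; dehydrogenation gives arene A10.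
- The substitution is unhindered, but A10 lacks the ester on C6''.
- Carboxylation of A10 at C6'', between the aryloxy and methyl groups, would compete with the far more electron-rich ring B.
- An ester carried from the start would break the symmetry of the dione and, on steric grounds, send the chlorine to the carbonyl remote from it, giving the isomer with the aryloxy group para to the ester.

The benzannulation places the ester by connectivity.

Key step: step 9

Remark on the chemistry: the target has no stereocentre, so no stereocontrol is needed. Orcinol is used anhydrous. ArB stands for 3-(methoxymethyl)-2,4-bis(methoxymethoxy)-6-methylphenyl, bonded through its C1 (the future C5').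

## Route

Step 1
Reactants: 1 orcinol (5-methylbenzene-1,3-diol)
Product: 2 1,3-bis(methoxymethoxy)-5-methylbenzene
Conditions: NaH (2.4 equiv), MOMCl (2.4 equiv), DMF, 0 °C → 25 °C
Reagents that add atoms: chloromethyl methyl ether (MOMCl), COCCl
Why: Williamson-type O-alkylation of both phenoxides; the MOM ethers later direct the lithiation and are removed together under acid.

Step 2
Reactants: 2 1,3-bis(methoxymethoxy)-5-methylbenzene
Product: 4 2-(methoxymethyl)-1,3-bis(methoxymethoxy)-5-methylbenzene, via aryllithium 3 (not isolated)
Conditions: n-BuLi (1.1 equiv), THF, 0 °C; then MOMCl (1.3 equiv), −78 °C → 25 °C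
Reagents that add atoms: chloromethyl methyl ether (MOMCl), COCCl
Why: Directed ortho-metalation occurs at the carbon between the two MOM ethers (cooperative coordination), and aryllithium 3 is alkylated by MOMCl (SN2) to give the benzylic methyl ether that fixes the future C1'.

Step 3
Reactants: 4 2-(methoxymethyl)-1,3-bis(methoxymethoxy)-5-methylbenzene
Product: 5 1-bromo-3-(methoxymethyl)-2,4-bis(methoxymethoxy)-6-methylbenzene
Conditions: NBS (1.0 equiv), MeCN, −20 °C → 0 °C
Reagents that add atoms: N-bromosuccinimide, O=C1CCC(=O)N1Br
Why: Electrophilic aromatic bromination; the two free positions of 4 are equivalent by symmetry (each para to one MOM ether and ortho to the other), so only one monobromide can form, and the first bromine slows a second substitution.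

Step 4
Reactants: 5 1-bromo-3-(methoxymethyl)-2,4-bis(methoxymethoxy)-6-methylbenzene
Product: 8 3-(methoxymethyl)-2,4-bis(methoxymethoxy)-6-methylphenol (ArB–OH), via aryllithium 6 (not isolated), via dimethyl arylboronate 7 (not isolated)
Conditions: n-BuLi (1.1 equiv), THF, −78 °C; B(OMe)3 (1.5 equiv), −78 °C → 0 °C; then H2O2 (30% aq.), NaOH (aq.), 0 °C → 25 °C
Reagents that add atoms: hydrogen peroxide, OO
Why: Bromine–lithium exchange, borylation and oxidative 1,2-shift of the aryl group from boron to oxygen turn C–Br into the C5' hydroxyl without change of position.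

Step 5
Reactants: 8 3-(methoxymethyl)-2,4-bis(methoxymethoxy)-6-methylphenol
Product: 9 (E)-1,2-dichloroethenyl ether ArB–O–C(Cl)=CHCl
Conditions: KH (1.3 equiv), THF, 0 °C; trichloroethylene (1.2 equiv), 0 °C → 25 °C
Reagents that add atoms: trichloroethylene, ClC=C(Cl)Cl
Why: Base converts trichloroethylene into dichloroacetylene, to which the potassium phenoxide adds in anti fashion (E geometry); the attack is on an unhindered sp carbon, so the two ortho substituents of the phenoxide do not interfere.

Step 6
Reactants: 9 (E)-1,2-dichloroethenyl ether ArB–O–C(Cl)=CHCl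
Product: 13 tert-butyl{[3-(ArB-oxy)prop-2-yn-1-yl]oxy}dimethylsilane, via chloroalkynyl ether 10 (not isolated), via lithium alkynyl ether 11 (not isolated), via lithium alkoxide 12 (not isolated)
Conditions: n-BuLi (2.3 equiv), THF, −78 °C → −40 °C; (CH2O)n (3 equiv), −40 °C → 0 °C; then TBSCl (1.5 equiv), imidazole, DMF, 0 °C → 25 °C
Reagents that add atoms: formaldehyde (as paraformaldehyde), C=O; tert-butyldimethylsilyl chloride, CC(C)(C)[Si](C)(C)Cl
Why: Deprotonation and loss of LiCl give 10, chlorine–lithium exchange gives 11, which adds to formaldehyde; silylation of 12 in the same flask avoids handling the acid-sensitive propargylic alcohol.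

Step 7
Reactants: 14 dimethyl 2-(propan-2-ylidene)propanedioate (dimethyl isopropylidenemalonate)
Product: 15 2-(methoxycarbonyl)-3-methylbut-2-enoic acid
Conditions: KOH (1.0 equiv), MeOH, 0 °C → 25 °C; then HCl (aq.)
Reagents that add atoms: potassium hydroxide, [K+].[OH-]
Why: Mono-saponification of a geminal diester; the carboxylate formed first shields the remaining ester from hydroxide.

Step 8
Reactants: 15 2-(methoxycarbonyl)-3-methylbut-2-enoic acid
Product: 16 methyl 2-(chlorocarbonyl)-3-methylbut-2-enoate
Conditions: (COCl)2 (1.3 equiv), DMF (cat.), CH2Cl2, 0 °C → 25 °C; volatiles removed, used crude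
Reagents that add atoms: oxalyl chloride, O=C(Cl)C(=O)Cl
Why: Standard acid chloride formation through the chloroiminium species from DMF and oxalyl chloride.

Step 9
Reactants: 13 tert-butyl{[3-(ArB-oxy)prop-2-yn-1-yl]oxy}dimethylsilane; 16 methyl 2-(chlorocarbonyl)-3-methylbut-2-enoate
Product: 20 methyl 2-(ArB-oxy)-3-({[tert-butyl(dimethyl)silyl]oxy}methyl)-4-hydroxy-6-methylbenzoate, via vinylketene 17 (not isolated), via cyclobutenone 18 (not isolated), via dienylketene 19 (not isolated)
Conditions: 16 (1.5 equiv) added over 3 h to 13 and Et3N (3 equiv), toluene, 25 °C; then 110 °C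
Reagents that add atoms: none
Why: Danheiser-type benzannulation: Et3N effects 1,4-dehydrochlorination of 16 to vinylketene 17, whose electrophilic carbonyl carbon is attacked by the nucleophilic β-carbon of alkynyl ether 13 (the carbon bearing CH2OTBS), and the ketene/alkyne [2+2] cycloaddition closes the four-membered ring of 18 (bonds C3''–C2'' and C1''–C6''). On heating, 18 opens by conrotatory 4π electrocyclic cleavage of the C3''–C6'' bond to dienylketene 19, and ring C is closed by thermal disrotatory 6π electrocyclisation (bond C3''–C4''), followed by tautomerisation of the cyclohexadienone to the phenol. The closest known reaction type is the benzannulation of vinylketenes, generated from cyclobutenones or diazo ketones, with alkoxy- and siloxyalkynes to give 3-alkoxyphenols. Connectivity places every substituent: the ketene carbonyl becomes C3''–OH, the alkyne carbons become C2'' (CH2OTBS) and C1'' (O–ArB), and the α-, β- and γ-carbons of 17 become C6'' (CO2CH3), C5'' (CH3) and C4'' (H). No stereocentre is set: the quaternary carbon of racemic 18 is destroyed on ring opening, and since that opening is reversible either rotation can funnel into the isomer of 19 that cyclises. The step needs the correct orientation of the [2+2] event, which the oxygen-induced polarisation of the alkynyl ether should secure, and reaction of 17 through its C=C bond rather than as a hetero-diene through the ester carbonyl, which is expected because an ester carbonyl is a poor 4π partner. The ether bond with four ortho substituents is never formed at an arene; it is already present in 13 and ring C grows around it.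

Step 10
Reactants: 20 methyl 2-(ArB-oxy)-3-({[tert-butyl(dimethyl)silyl]oxy}methyl)-4-hydroxy-6-methylbenzoate
Product: 21 methyl 2-(ArB-oxy)-4-hydroxy-3-(hydroxymethyl)-6-methylbenzoate
Conditions: Bu4NF (1.2 equiv), AcOH (1.2 equiv), THF, 0 °C
Reagents that add atoms: none
Why: Fluoride-induced desilylation; the acetic acid buffer keeps the phenol protonated so that no ortho-quinone methide forms, and MOM ethers and esters are inert.

Step 11
Reactants: 21 methyl 2-(ArB-oxy)-4-hydroxy-3-(hydroxymethyl)-6-methylbenzoate
Product: 22 methyl 2-(ArB-oxy)-3-formyl-4-hydroxy-6-methylbenzoate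
Conditions: MnO2 (activated, 15 equiv), CH2Cl2, 25 °C
Reagents that add atoms: none
Why: Chemoselective oxidation of the benzylic alcohol to the salicylaldehyde; MnO2 should leave the phenol, the benzylic methyl ether of ring B and the acetals untouched.

Step 12
Reactants: 22 methyl 2-(ArB-oxy)-3-formyl-4-hydroxy-6-methylbenzoate
Product: 23 methyl 2-[2,4-dihydroxy-3-(methoxymethyl)-6-methylphenoxy]-3-formyl-4-hydroxy-6-methylbenzoate
Conditions: HCl (1.25 M in MeOH), 25 °C → 40 °C; aqueous work-up
Reagents that add atoms: none
Why: Acid-catalysed acetal exchange removes both MOM groups as dimethoxymethane; in methanol the ionisable benzylic methyl ether can only exchange with the solvent (degenerate), and any dimethyl acetal of the aldehyde reverts on aqueous work-up.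

Step 13
Reactants: 23 methyl 2-[2,4-dihydroxy-3-(methoxymethyl)-6-methylphenoxy]-3-formyl-4-hydroxy-6-methylbenzoate; 24 methyl 2,4-dihydroxy-6-methylbenzoate (methyl orsellinate)
Product: 25 praesorether F, methyl 2-{2,4-dihydroxy-3-[(2,6-dihydroxy-3-(methoxycarbonyl)-4-methylphenyl)methyl]-6-methylphenoxy}-3-formyl-4-hydroxy-6-methylbenzoate
Conditions: 23 added over 6 h to 24 (10 equiv) and TsOH·H2O (0.1 equiv), 1,4-dioxane, 60 °C
Reagents that add atoms: none
Why: Acid-induced loss of methanol gives the ortho-quinone methide (benzylic cation) of ring B, which alkylates 24 at C3 in a Friedel–Crafts alkylation; C3 between the two hydroxyls is the expected site in 6-alkyl-2,4-dihydroxybenzoates because C5 is crowded by the methyl group, and slow addition keeps 23 dilute so that excess 24 outruns self-alkylation at C3'.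

## Compound list

1 | orcinol (5-methylbenzene-1,3-diol) | Cc1cc(O)cc(O)c1 | starting material
2 | 1,3-bis(methoxymethoxy)-5-methylbenzene | COCOc1cc(C)cc(OCOC)c1 | intermediate
3 | [2,6-bis(methoxymethoxy)-4-methylphenyl]lithium | [Li]c1c(OCOC)cc(C)cc1OCOC | intermediate (not isolated)
4 | 2-(methoxymethyl)-1,3-bis(methoxymethoxy)-5-methylbenzene | COCc1c(OCOC)cc(C)cc1OCOC | intermediate
5 | 1-bromo-3-(methoxymethyl)-2,4-bis(methoxymethoxy)-6-methylbenzene | COCc1c(OCOC)cc(C)c(Br)c1OCOC | intermediate
6 | [3-(methoxymethyl)-2,4-bis(methoxymethoxy)-6-methylphenyl]lithium | [Li]c1c(C)cc(OCOC)c(COC)c1OCOC | intermediate (not isolated)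
7 | dimethyl [3-(methoxymethyl)-2,4-bis(methoxymethoxy)-6-methylphenyl]boronate | COB(OC)c1c(C)cc(OCOC)c(COC)c1OCOC | intermediate (not isolated)
8 | 3-(methoxymethyl)-2,4-bis(methoxymethoxy)-6-methylphenol | Oc1c(C)cc(OCOC)c(COC)c1OCOC | intermediate
9 | 1-{[(E)-1,2-dichloroethenyl]oxy}-3-(methoxymethyl)-2,4-bis(methoxymethoxy)-6-methylbenzene | Cl/C=C(/Cl)Oc1c(C)cc(OCOC)c(COC)c1OCOC | intermediate
10 | 1-[(chloroethynyl)oxy]-3-(methoxymethyl)-2,4-bis(methoxymethoxy)-6-methylbenzene | ClC#COc1c(C)cc(OCOC)c(COC)c1OCOC | intermediate (not isolated)
11 | {[3-(methoxymethyl)-2,4-bis(methoxymethoxy)-6-methylphenoxy]ethynyl}lithium | [Li]C#COc1c(C)cc(OCOC)c(COC)c1OCOC | intermediate (not isolated)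
12 | lithium 3-[3-(methoxymethyl)-2,4-bis(methoxymethoxy)-6-methylphenoxy]prop-2-yn-1-olate | [Li]OCC#COc1c(C)cc(OCOC)c(COC)c1OCOC | intermediate (not isolated)
13 | tert-butyl({3-[3-(methoxymethyl)-2,4-bis(methoxymethoxy)-6-methylphenoxy]prop-2-yn-1-yl}oxy)dimethylsilane | CC(C)(C)[Si](C)(C)OCC#COc1c(C)cc(OCOC)c(COC)c1OCOC | intermediate
14 | dimethyl 2-(propan-2-ylidene)propanedioate | COC(=O)C(=C(C)C)C(=O)OC | starting material
15 | 2-(methoxycarbonyl)-3-methylbut-2-enoic acid | COC(=O)C(=C(C)C)C(=O)O | intermediate
16 | methyl 2-(chlorocarbonyl)-3-methylbut-2-enoate | COC(=O)C(=C(C)C)C(Cl)=O | intermediate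
17 | methyl 3-methyl-2-(oxomethylidene)but-3-enoate (vinylketene) | COC(=O)C(=C=O)C(C)=C | intermediate (not isolated)
18 | methyl 3-({[tert-butyl(dimethyl)silyl]oxy}methyl)-2-[3-(methoxymethyl)-2,4-bis(methoxymethoxy)-6-methylphenoxy]-4-oxo-1-(prop-1-en-2-yl)cyclobut-2-ene-1-carboxylate (racemic) | COC(=O)C1(C(C)=C)C(=O)C(CO[Si](C)(C)C(C)(C)C)=C1Oc1c(C)cc(OCOC)c(COC)c1OCOC | intermediate (not isolated)
19 | methyl (2Z)-4-({[tert-butyl(dimethyl)silyl]oxy}methyl)-3-[3-(methoxymethyl)-2,4-bis(methoxymethoxy)-6-methylphenoxy]-5-oxo-2-(prop-1-en-2-yl)penta-2,4-dienoate (dienylketene) | C=C(C)/C(C(=O)OC)=C(Oc1c(C)cc(OCOC)c(COC)c1OCOC)\C(CO[Si](C)(C)C(C)(C)C)=C=O | intermediate (not isolated)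
20 | methyl 3-({[tert-butyl(dimethyl)silyl]oxy}methyl)-4-hydroxy-2-[3-(methoxymethyl)-2,4-bis(methoxymethoxy)-6-methylphenoxy]-6-methylbenzoate | COC(=O)c1c(C)cc(O)c(CO[Si](C)(C)C(C)(C)C)c1Oc1c(C)cc(OCOC)c(COC)c1OCOC | intermediate
21 | methyl 4-hydroxy-3-(hydroxymethyl)-2-[3-(methoxymethyl)-2,4-bis(methoxymethoxy)-6-methylphenoxy]-6-methylbenzoate | COC(=O)c1c(C)cc(O)c(CO)c1Oc1c(C)cc(OCOC)c(COC)c1OCOC | intermediate
22 | methyl 3-formyl-4-hydroxy-2-[3-(methoxymethyl)-2,4-bis(methoxymethoxy)-6-methylphenoxy]-6-methylbenzoate | COC(=O)c1c(C)cc(O)c(C=O)c1Oc1c(C)cc(OCOC)c(COC)c1OCOC | intermediate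
23 | methyl 2-[2,4-dihydroxy-3-(methoxymethyl)-6-methylphenoxy]-3-formyl-4-hydroxy-6-methylbenzoate | COC(=O)c1c(C)cc(O)c(C=O)c1Oc1c(C)cc(O)c(COC)c1O | intermediate
24 | methyl 2,4-dihydroxy-6-methylbenzoate (methyl orsellinate) | COC(=O)c1c(C)cc(O)cc1O | starting material
25 | praesorether F | COC(=O)c1c(C)cc(O)c(Cc2c(O)cc(C)c(Oc3c(C=O)c(O)cc(C)c3C(=O)OC)c2O)c1O | target

## Step count and least certain steps

Total: 13 steps. Longest linear sequence: 11 steps (steps 1 to 6 and 9 to 13); steps 7 and 8 form a two-step branch.

Step 9 (key step). The main risk is capture of the first-formed ketene–alkyne adduct by a path other than four-ring closure: through the ester oxygen (hetero-[4+2], pyranone formation) or through the γ-carbon of the dienolate (regioisomeric arene). Also possible are dimerisation of 17 before it meets 13, and closure of 19 through the ester carbonyl instead of the alkene. The fallback is a conventional SNAr that sets out from 8 and comes back at 23.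
- 3-Fluoro-5-methylphenol is brominated para to the hydroxyl (NBS) to 4-bromo-3-fluoro-5-methylphenol F1.
- Protection (NaH, MOMCl) gives 2-bromo-1-fluoro-5-(methoxymethoxy)-3-methylbenzene F2.
- Bromine–magnesium exchange (i-PrMgCl·LiCl) and methyl chloroformate give methyl 2-fluoro-4-(methoxymethoxy)-6-methylbenzoate F3.
- Magnesiation between fluorine and the MOM ether (TMPMgCl·LiCl) and formylation (DMF) give methyl 2-fluoro-3-formyl-4-(methoxymethoxy)-6-methylbenzoate F4.
- The potassium salt of 8 (K2CO3, DMSO, 60 °C) displaces the fluoride of F4, which is activated by the ortho formyl and ortho ester groups, to give methyl 3-formyl-4-(methoxymethoxy)-2-[3-(methoxymethyl)-2,4-bis(methoxymethoxy)-6-methylphenoxy]-6-methylbenzoate F5.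
- The conditions of step 12 remove all three MOM groups from F5 and deliver 23.

Step 13. The likely failures are self-alkylation of 23 at its own C3' (oligomerisation), attack at C5 of 24, and further alkylation of the product. The fallback sets out from 22 and comes back at 25, and reverses the order of bridging and deprotection. 22 is added to excess 24 and BF3·OEt2 in CH2Cl2 at −40 °C. Ionisation of the benzylic methyl ether, now flanked by two MOM ethers with no free hydroxyl on ring B, and alkylation of 24 at C3 would give methyl 2-{3-[(2,6-dihydroxy-3-(methoxycarbonyl)-4-methylphenyl)methyl]-2,4-bis(methoxymethoxy)-6-methylphenoxy}-3-formyl-4-hydroxy-6-methylbenzoate F6. HCl in MeOH then gives 25. This detour also bypasses 23 and therefore step 12.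

Step 6. The likely failures are competing ring lithiation next to a MOM ether by the excess n-BuLi, incomplete chlorine–lithium exchange, and hydration of the alkynyl ether during work-up. The fallback sets out from 8 and comes back at 13, and replaces the organolithium chemistry by a copper-catalysed C–O coupling.
- (tert-Butyldimethylsilyloxy)acetaldehyde is converted with CBr4/PPh3 into tert-butyl[(3,3-dibromoprop-2-en-1-yl)oxy]dimethylsilane F7.
- Coupling of 8 with F7 (CuI, 2,2'-bipyridine, K3PO4, toluene, 110 °C) at the C–Br bond trans to the chain gives tert-butyl({(2Z)-3-bromo-3-[3-(methoxymethyl)-2,4-bis(methoxymethoxy)-6-methylphenoxy]prop-2-en-1-yl}oxy)dimethylsilane F8.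
- KOt-Bu (THF, −40 °C) removes HBr by anti elimination and gives 13.

Step 3. The likely failures are over-bromination of the very electron-rich ring and loss of the acid-labile benzylic ether or MOM groups through traces of HBr. The fallback sets out from 4 and comes back at 8. Directed lithiation next to a MOM ether (s-BuLi, TMEDA, THF, −78 °C) gives 6 directly, and borylation and oxidation as in step 4 give 8 without passing through 5. No new compound is made (entry F0).

## Further compounds

F1 | step 9 | 4-bromo-3-fluoro-5-methylphenol | Cc1cc(O)cc(F)c1Br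
F2 | step 9 | 2-bromo-1-fluoro-5-(methoxymethoxy)-3-methylbenzene | COCOc1cc(C)c(Br)c(F)c1
F3 | step 9 | methyl 2-fluoro-4-(methoxymethoxy)-6-methylbenzoate | COCOc1cc(C)c(C(=O)OC)c(F)c1
F4 | step 9 | methyl 2-fluoro-3-formyl-4-(methoxymethoxy)-6-methylbenzoate | COCOc1cc(C)c(C(=O)OC)c(F)c1C=O
F5 | step 9 | methyl 3-formyl-4-(methoxymethoxy)-2-[3-(methoxymethyl)-2,4-bis(methoxymethoxy)-6-methylphenoxy]-6-methylbenzoate | COC(=O)c1c(C)cc(OCOC)c(C=O)c1Oc1c(C)cc(OCOC)c(COC)c1OCOC
F6 | step 13 | methyl 2-{3-[(2,6-dihydroxy-3-(methoxycarbonyl)-4-methylphenyl)methyl]-2,4-bis(methoxymethoxy)-6-methylphenoxy}-3-formyl-4-hydroxy-6-methylbenzoate | COC(=O)c1c(C)cc(O)c(Cc2c(OCOC)cc(C)c(Oc3c(C=O)c(O)cc(C)c3C(=O)OC)c2OCOC)c1O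
F7 | step 6 | tert-butyl[(3,3-dibromoprop-2-en-1-yl)oxy]dimethylsilane | CC(C)(C)[Si](C)(C)OCC=C(Br)Br
F8 | step 6 | tert-butyl({(2Z)-3-bromo-3-[3-(methoxymethyl)-2,4-bis(methoxymethoxy)-6-methylphenoxy]prop-2-en-1-yl}oxy)dimethylsilane | CC(C)(C)[Si](C)(C)OC/C=C(\Br)Oc1c(C)cc(OCOC)c(COC)c1OCOC
F0 | step 3 | none | none
A1 | alternative 1 | 2,4-dimethoxy-6-methylphenol | COc1cc(C)c(O)c(OC)c1
A2 | alternative 1 | methyl 2-fluoro-3-formyl-4-methoxy-6-methylbenzoate | COC(=O)c1c(C)cc(OC)c(C=O)c1F
A3 | alternative 1 | methyl 2-(2,4-dimethoxy-6-methylphenoxy)-3-formyl-4-methoxy-6-methylbenzoate | COC(=O)c1c(C)cc(OC)c(C=O)c1Oc1c(C)cc(OC)cc1OC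
A4 | alternative 2 | methyl 3-[3-(methoxymethyl)-2,4-bis(methoxymethoxy)-6-methylphenoxy]prop-2-ynoate | COC(=O)C#COc1c(C)cc(OCOC)c(COC)c1OCOC
A5 | alternative 2 | 3-formyl-4-hydroxy-6-methyl-2H-pyran-2-one | Cc1cc(O)c(C=O)c(=O)o1
A6 | alternative 2 | methyl 4-formyl-5-hydroxy-8-[3-(methoxymethyl)-2,4-bis(methoxymethoxy)-6-methylphenoxy]-1-methyl-3-oxo-2-oxabicyclo[2.2.2]octa-5,7-diene-7-carboxylate (racemic) | O=CC12C(O)=CC(C)(OC1=O)C(C(=O)OC)=C2Oc1c(C)cc(OCOC)c(COC)c1OCOC
A7 | alternative 3 | 5-methylcyclohexane-1,3-dione | CC1CC(=O)CC(=O)C1
A8 | alternative 3 | 2-chloro-4-methyl-6-oxocyclohex-1-ene-1-carbaldehyde (racemic) | CC1CC(Cl)=C(C=O)C(=O)C1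
A9 | alternative 3 | 2-[3-(methoxymethyl)-2,4-bis(methoxymethoxy)-6-methylphenoxy]-4-methyl-6-oxocyclohex-1-ene-1-carbaldehyde (racemic) | CC1CC(Oc2c(C)cc(OCOC)c(COC)c2OCOC)=C(C=O)C(=O)C1
A10 | alternative 3 | 2-hydroxy-6-[3-(methoxymethyl)-2,4-bis(methoxymethoxy)-6-methylphenoxy]-4-methylbenzaldehyde | Cc1cc(O)c(C=O)c(Oc2c(C)cc(OCOC)c(COC)c2OCOC)c1
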